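Readings and results were generated by integration for substances that don't exist, noise included.

The question before me was whether the flask with 1.80 equiv of coupling partner, the epsilon run followed on, would gain from standing until 40 min, or whether my next run had to charge something else.

| setting | epsilon | beta | flask |
|---|---|---|---|
| substrate | 30 mM | 30 mM | 30 mM |
| coupling partner | 1.8 equiv | 2.7 equiv | 1.80 equiv |
| remark | the very flask that is asked about, followed so far | run made earlier |  |
| time |  |  | 40 min |

| run | time / min | isomer of the product / % | target / % |
|---|---|---|---|
| epsilon | 1.50 | 79.6 | 1.3 |
| epsilon | 2.50 | 84.3 | 0 |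
| epsilon | 4.00 | 86.9 | 0.2 |
| epsilon | 8.00 | 87.6 | 1.3 |
| epsilon | 12.0 | 87.7 | 0.5 |
| epsilon | 20.0 | 88.5 | 0.4 |
| beta | 3.00 | 92.9 | 0.3 |
| beta | 5.00 | 94.7 | 0.7 |
| beta | 8.00 | 95.9 | 0.2 |
| beta | 15.0 | 96.1 | 1.1 |
| beta | 25.0 | 96.2 | 0.6 |
| beta | 40.0 | 96.7 | 0 |

(each reading ± 0.5 percentage points)

* at 40 min, what has stopped the reaction, if anything has (forward and back rates have come level / all of the substrate has reacted / the coupling partner has run out first / it is still moving)
* amount of isomer of the product at 40 min, in percent of the substrate charged

- the reaction counts as stopped when no species that holds the substrate changes by six tenths of a point or more over the second half of the time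

In epsilon the isomer of the product rose 0.9 percentage points between 8.00 min and 20.0 min, with readings scattering by 0.5 points, so I replaced each tail by the mean of its last 3 readings. Epsilon's tail gave 87.9% isomer. Neither isomer nor target accounted for 11.3% of the substrate in epsilon and 3.10% in beta.

I supposed that substrate falls at k[substrate][coupling partner]. Then minus the logarithm of the fraction left equals k times the mean [coupling partner] times the time. If that product grows in step with the charge, the logarithm divided by the equivalents is a constant. Epsilon gave 1.21 and beta 1.29, and their mean, 1.25, is the dose per equivalent. Beta's value applied to epsilon leaves 9.87%, an error of 1.4 points. So I decided to change the charge of partner, not the time, and expected 87.9% isomer at 40 min.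

The forecast said: the coupling partner has run out first, with isomer at 88.2%, on the ground that “the partner is being lost to a competing decay”.

The flask gave: the coupling partner has run out first, with isomer at 88.2%.

    intermediate ⇌ isomer of the product (K = 160, k = 0.108 s⁻¹)
    crystals ⇌ released group, rate k2*(cs2 - [released group]) while solid is left; crystals form when [released group] > cs2 (solubility = 29.0 mM, k = 12.0 s⁻¹)
    intermediate ⇌ target (K = 0.741, k = 0.312 s⁻¹)
    substrate + coupling partner → intermediate + released group (k = 2.17 M⁻¹ s⁻¹)
    2 coupling partner → homo dimer (k = 0.870 M⁻¹ s⁻¹)

At 40.0 min the flask held 0% of its coupling partner, the limiting reagent, and 11% of its substrate, a dose per equivalent of 1.23. The 13.6 mM of homo dimer took half of the charge, and the same run without that step gave 98.9% isomer, so dimer formation is a part of the reason. The main reason for the 88.2% of isomer is the falling back of target to intermediate: the same run without it gave 6.99%. For the neighbouring flask with 0.450 equiv, the dose reckons 57.0% of the substrate left, and that flask held 62%.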